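**Plan**

1. Retrosynthesis: (a) the hydroxyquinone is unmasked last from a 1,2,4,5-tetramethoxyarene; (b) the side chain is cut at C2'–C3' (sp3–sp2 cross-coupling) into a ring-bound vinyl group and an aryl-substituted (E)-vinyl iodide; (c) the C2 methylidene is traced back to a C2 carbinol; (d) the carbocycle is cut at C4–C5 and C1–C2 together.
2. Ring numbering as in the target: C1 quaternary carbon, C2 methylidene carbon, C3 CH(CH3), C4–C6 methylenes; C1' is the first side-chain carbon.
3. Feature that allows the double cut: C1 carries C1' and sits next to C2 (a masked carbonyl), an aldol pattern; C5 is γ to C1' through C6 and C4 is β to C2 through C3, a vinylogous Michael pattern. Each half is an α-methyl enal: C5–C6–C1(CH3)–C1'HO is tiglic aldehyde and C2HO–C3(CH3)=C4H2 is methacrolein.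
4. Forward order: the ring is made first in one amine-catalysed operation (C4–C5, then C1–C2); then ring C=C hydrogenation, CHO to vinyl, hydroboration/Suzuki coupling with the arene fragment, C2 oxidation and methylenation, quinone last.
5. Stereochemistry: C1 and C3 come from the catalyst-controlled aldol ring closure (C3 by dynamic kinetic resolution α to the acceptor aldehyde); the C2 carbinol centre is erased later; the side-chain E geometry comes from syn-hydrozirconation/iodination and a stereoretentive coupling.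

Key step: step 1

Assumption: the quinine-derived primary amine is taken to deliver the (1S,5R,6S) series in step 1; its quinidine-derived pseudoenantiomer would be used if the sense of induction proves opposite.

**Route**

Step 1
Reactants: 1 tiglic aldehyde, (2E)-2-methylbut-2-enal; 2 methacrolein, 2-methylprop-2-enal
Product: 4 (1S,5R,6S)-6-hydroxy-1,5-dimethylcyclohex-2-ene-1-carbaldehyde, via enedial 3 (not isolated)
Conditions: 9-amino-9-deoxy-epi-quinine (20 mol %), CF3CO2H (40 mol %), CHCl3, 0 °C to rt, slow addition of 2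
Reagents that add atoms: none
Why: Proposed new method: the primary amine condenses with 1 to a 1-amino-2-methylbuta-1,3-diene (dienamine) whose γ-carbon adds to the β-carbon of methacrolein held as its iminium ion (vinylogous Michael, C4–C5 bond, target numbering), and after hydrolysis to enedial 3 a second dienamine of the enal end attacks the saturated formyl group through its α-carbon (aldol, C1–C2 bond), so the ring closes in the 6-(enolexo)-exo-trig mode and the quaternary carbon, having no α-hydrogen, cannot dehydrate. The closest known reaction type is the amine-catalysed formal [3+3] union of two enals (dienamine γ-Michael, then α-aldol) together with the enamine-catalysed 6-enolexo aldolization of dialdehydes. C1 and the carbinol carbon are set in the chair-like aldol transition state, in which the catalyst-bearing enamine carbon and the developing hydroxyl should lie anti and equatorial (C1 methyl axial) while the chiral amine selects the enamine face and so the absolute sense. C3 is α to the acceptor aldehyde of 3, epimerises through its own enamine and should be drawn into the ring with its methyl equatorial (dynamic kinetic resolution), that is trans to the hydroxyl and cis to the formyl group. The step needs donor/acceptor discrimination and γ- before α-reactivity: only 1 has γ-hydrogens and its α-carbon is fully substituted, 2 has an unhindered β-methylene and no γ-hydrogen, and the E-configured C=C of 3 cannot be accommodated in the alternative six-membered closure through the formyl carbon.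

Step 2
Reactants: 4 (1S,5R,6S)-6-hydroxy-1,5-dimethylcyclohex-2-ene-1-carbaldehyde
Product: 5 (1S,5R,6S)-6-[(tert-butyldimethylsilyl)oxy]-1,5-dimethylcyclohex-2-ene-1-carbaldehyde
Conditions: TBSOTf, 2,6-lutidine, CH2Cl2, −78 to 0 °C
Reagents that add atoms: tert-butyldimethylsilyl trifluoromethanesulfonate, CC(C)(C)[Si](C)(C)OS(=O)(=O)C(F)(F)F
Why: Silylation of the hindered secondary alcohol with a silyl triflate and a non-nucleophilic base blocks retro-aldol cleavage in the basic steps that follow; the aldehyde has no α-hydrogen and cannot epimerise.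

Step 3
Reactants: 5 (1S,5R,6S)-6-[(tert-butyldimethylsilyl)oxy]-1,5-dimethylcyclohex-2-ene-1-carbaldehyde
Product: 6 (1S,2S,3R)-2-[(tert-butyldimethylsilyl)oxy]-1,3-dimethylcyclohexane-1-carbaldehyde
Conditions: H2 (1 atm), Pd/C (10 %), EtOAc, rt
Reagents that add atoms: none
Why: Heterogeneous catalytic hydrogenation should saturate the cis-disubstituted ring alkene, the only C=C present, leaving aldehyde and silyl ether untouched and creating no stereocentre.

Step 4
Reactants: 6 (1S,2S,3R)-2-[(tert-butyldimethylsilyl)oxy]-1,3-dimethylcyclohexane-1-carbaldehyde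
Product: 7 tert-butyl{[(1S,2R,6R)-2-ethenyl-2,6-dimethylcyclohexyl]oxy}dimethylsilane
Conditions: Ph3PCH3Br, KN(SiMe3)2, THF, 0 °C to rt
Reagents that add atoms: methyltriphenylphosphonium bromide, C[P+](c1ccccc1)(c1ccccc1)c1ccccc1.[Br-]
Why: Wittig methylenation of a non-enolisable aldehyde turns C1'HO into the vinyl group C1'=C2' without touching the ring stereocentres.

Step 5
Reactants: 8 1,2,4,5-tetramethoxybenzene; 9 1-bromobut-2-yne
Product: 11 3-(but-2-yn-1-yl)-1,2,4,5-tetramethoxybenzene, via aryllithium 10 (not isolated)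
Conditions: n-BuLi, THF, 0 °C; then 9, −78 °C to rt
Reagents that add atoms: none
Why: Directed ortho-lithiation at the ring position flanked by two methoxy groups gives the aryllithium, which should displace the primary propargylic bromide by SN2 alkylation because attack at the methyl-substituted alkyne terminus (allene formation) is sterically disfavoured.

Step 6
Reactants: 11 3-(but-2-yn-1-yl)-1,2,4,5-tetramethoxybenzene
Product: 13 3-[(2E)-3-iodobut-2-en-1-yl]-1,2,4,5-tetramethoxybenzene, via alkenylzirconocene 12 (not isolated)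
Conditions: Cp2Zr(H)Cl (excess), THF, rt to 50 °C; then I2, 0 °C
Reagents that add atoms: iodine, [I][I]
Why: Hydrozirconation adds H and Zr syn, with zirconium settling on the less hindered methyl-bearing alkyne carbon after equilibration, and iodinolysis proceeds with retention, so the trisubstituted vinyl iodide should be E.

Step 7
Reactants: 7 tert-butyl{[(1S,2R,6R)-2-ethenyl-2,6-dimethylcyclohexyl]oxy}dimethylsilane; 13 3-[(2E)-3-iodobut-2-en-1-yl]-1,2,4,5-tetramethoxybenzene
Product: 15 tert-butyl({(1S,2R,6R)-2,6-dimethyl-2-[(3E)-3-methyl-5-(2,3,5,6-tetramethoxyphenyl)pent-3-en-1-yl]cyclohexyl}oxy)dimethylsilane, via alkylborane 14 (not isolated)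
Conditions: 9-BBN dimer, THF, rt to 60 °C; then 13, PdCl2(dppf), AsPh3, Cs2CO3, DMF/H2O, rt
Reagents that add atoms: none
Why: Anti-Markovnikov hydroboration of the only monosubstituted alkene followed by B-alkyl Suzuki–Miyaura cross-coupling joins C2' to C3' with retention of the vinyl iodide geometry.

Step 8
Reactants: 15 tert-butyl({(1S,2R,6R)-2,6-dimethyl-2-[(3E)-3-methyl-5-(2,3,5,6-tetramethoxyphenyl)pent-3-en-1-yl]cyclohexyl}oxy)dimethylsilane
Product: 16 (1S,2R,6R)-2,6-dimethyl-2-[(3E)-3-methyl-5-(2,3,5,6-tetramethoxyphenyl)pent-3-en-1-yl]cyclohexan-1-ol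
Conditions: Bu4NF, THF, 60 °C
Reagents that add atoms: none
Why: Fluoride-induced desilylation of the hindered silyl ether; heating is tolerable because nothing base-sensitive is present.

Step 9
Reactants: 16 (1S,2R,6R)-2,6-dimethyl-2-[(3E)-3-methyl-5-(2,3,5,6-tetramethoxyphenyl)pent-3-en-1-yl]cyclohexan-1-ol
Product: 17 (2R,6R)-2,6-dimethyl-2-[(3E)-3-methyl-5-(2,3,5,6-tetramethoxyphenyl)pent-3-en-1-yl]cyclohexan-1-one
Conditions: Dess–Martin periodinane, CH2Cl2, rt
Reagents that add atoms: none
Why: Dess–Martin oxidation under non-basic conditions should give the 2,2,6-trisubstituted ketone without epimerising the α-methine carbon C3.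

Step 10
Reactants: 17 (2R,6R)-2,6-dimethyl-2-[(3E)-3-methyl-5-(2,3,5,6-tetramethoxyphenyl)pent-3-en-1-yl]cyclohexan-1-one
Product: 18 3-{(2E)-5-[(1R,3R)-1,3-dimethyl-2-methylidenecyclohexyl]-3-methylpent-2-en-1-yl}-1,2,4,5-tetramethoxybenzene
Conditions: Zn, CH2Br2, TiCl4, THF/CH2Cl2, 0 °C to rt
Reagents that add atoms: dibromomethane, BrCBr
Why: Takai–Lombardo methylenation uses a non-basic zinc/titanium methylene reagent that should convert the hindered, enolisable ketone into the exocyclic alkene without loss of the C3 configuration.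

Step 11
Reactants: 18 3-{(2E)-5-[(1R,3R)-1,3-dimethyl-2-methylidenecyclohexyl]-3-methylpent-2-en-1-yl}-1,2,4,5-tetramethoxybenzene
Product: 19 3-{(2E)-5-[(1R,3R)-1,3-dimethyl-2-methylidenecyclohexyl]-3-methylpent-2-en-1-yl}-2,5-dimethoxycyclohexa-2,5-diene-1,4-dione
Conditions: (NH4)2Ce(NO3)6, MeCN/H2O, 0 °C
Reagents that add atoms: water, O
Why: Oxidative demethylation of the electron-rich arene gives the para-quinone; either para pair of methoxy groups leads to the same 2,5-dimethoxy-3-alkylquinone, and isolated alkenes should be tolerated.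

Step 12
Reactants: 19 3-{(2E)-5-[(1R,3R)-1,3-dimethyl-2-methylidenecyclohexyl]-3-methylpent-2-en-1-yl}-2,5-dimethoxycyclohexa-2,5-diene-1,4-dione
Product: 20 metachromin A
Conditions: HClO4 (aq), THF, 0 °C
Reagents that add atoms: water, O
Why: Acid-catalysed hydrolysis of a vinylogous ester: the methoxy group next to the alkyl-bearing carbon belongs to the more electron-rich, more basic enone unit and should be exchanged for hydroxyl selectively, as is known for 3-alkyl-2,5-dimethoxybenzoquinones.

**Compound list**

1 | tiglic aldehyde, (2E)-2-methylbut-2-enal | C/C=C(\C)C=O | starting material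
2 | methacrolein, 2-methylprop-2-enal | C=C(C)C=O | starting material
3 | (2E)-2,6-dimethylhept-2-enedial (configuration at C6 mobile) | O=C/C(C)=C/CCC(C)C=O | intermediate
4 | (1S,5R,6S)-6-hydroxy-1,5-dimethylcyclohex-2-ene-1-carbaldehyde | O=C[C@@]1(C)C=CC[C@@H](C)[C@@H]1O | intermediate
5 | (1S,5R,6S)-6-[(tert-butyldimethylsilyl)oxy]-1,5-dimethylcyclohex-2-ene-1-carbaldehyde | O=C[C@@]1(C)C=CC[C@@H](C)[C@@H]1O[Si](C)(C)C(C)(C)C | intermediate
6 | (1S,2S,3R)-2-[(tert-butyldimethylsilyl)oxy]-1,3-dimethylcyclohexane-1-carbaldehyde | O=C[C@@]1(C)CCC[C@@H](C)[C@@H]1O[Si](C)(C)C(C)(C)C | intermediate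
7 | tert-butyl{[(1S,2R,6R)-2-ethenyl-2,6-dimethylcyclohexyl]oxy}dimethylsilane | C=C[C@@]1(C)CCC[C@@H](C)[C@@H]1O[Si](C)(C)C(C)(C)C | intermediate
8 | 1,2,4,5-tetramethoxybenzene | COc1cc(OC)c(OC)cc1OC | starting material
9 | 1-bromobut-2-yne | CC#CCBr | starting material
10 | (2,3,5,6-tetramethoxyphenyl)lithium | [Li]c1c(OC)c(OC)cc(OC)c1OC | intermediate
11 | 3-(but-2-yn-1-yl)-1,2,4,5-tetramethoxybenzene | CC#CCc1c(OC)c(OC)cc(OC)c1OC | intermediate
12 | chlorobis(cyclopentadienyl)[(2E)-4-(2,3,5,6-tetramethoxyphenyl)but-2-en-2-yl]zirconium | C/C(=C\Cc1c(OC)c(OC)cc(OC)c1OC)[Zr](Cl)(C1C=CC=C1)C1C=CC=C1 | intermediate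
13 | 3-[(2E)-3-iodobut-2-en-1-yl]-1,2,4,5-tetramethoxybenzene | COc1cc(OC)c(OC)c(C/C=C(\C)I)c1OC | intermediate
14 | 9-{2-[(1S,2S,3R)-2-[(tert-butyldimethylsilyl)oxy]-1,3-dimethylcyclohexyl]ethyl}-9-borabicyclo[3.3.1]nonane | B1(CC[C@@]2(C)CCC[C@@H](C)[C@@H]2O[Si](C)(C)C(C)(C)C)C2CCCC1CCC2 | intermediate
15 | tert-butyl({(1S,2R,6R)-2,6-dimethyl-2-[(3E)-3-methyl-5-(2,3,5,6-tetramethoxyphenyl)pent-3-en-1-yl]cyclohexyl}oxy)dimethylsilane | COc1cc(OC)c(OC)c(C/C=C(\C)CC[C@@]2(C)CCC[C@@H](C)[C@@H]2O[Si](C)(C)C(C)(C)C)c1OC | intermediate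
16 | (1S,2R,6R)-2,6-dimethyl-2-[(3E)-3-methyl-5-(2,3,5,6-tetramethoxyphenyl)pent-3-en-1-yl]cyclohexan-1-ol | COc1cc(OC)c(OC)c(C/C=C(\C)CC[C@@]2(C)CCC[C@@H](C)[C@@H]2O)c1OC | intermediate
17 | (2R,6R)-2,6-dimethyl-2-[(3E)-3-methyl-5-(2,3,5,6-tetramethoxyphenyl)pent-3-en-1-yl]cyclohexan-1-one | COc1cc(OC)c(OC)c(C/C=C(\C)CC[C@@]2(C)CCC[C@@H](C)C2=O)c1OC | intermediate
18 | 3-{(2E)-5-[(1R,3R)-1,3-dimethyl-2-methylidenecyclohexyl]-3-methylpent-2-en-1-yl}-1,2,4,5-tetramethoxybenzene | COc1cc(OC)c(OC)c(C/C=C(\C)CC[C@@]2(C)CCC[C@@H](C)C2=C)c1OC | intermediate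
19 | 3-{(2E)-5-[(1R,3R)-1,3-dimethyl-2-methylidenecyclohexyl]-3-methylpent-2-en-1-yl}-2,5-dimethoxycyclohexa-2,5-diene-1,4-dione | COC1=CC(=O)C(OC)=C(C/C=C(\C)CC[C@@]2(C)CCC[C@@H](C)C2=C)C1=O | intermediate
20 | metachromin A, 3-{(2E)-5-[(1R,3R)-1,3-dimethyl-2-methylidenecyclohexyl]-3-methylpent-2-en-1-yl}-2-hydroxy-5-methoxycyclohexa-2,5-diene-1,4-dione | C=C1[C@H](C)CCC[C@]1(C)CC/C(C)=C/CC1=C(O)C(=O)C=C(OC)C1=O | target

**Totals**

Total step count: 12. Longest linear sequence: 10 steps (steps 1–4 and 7–12); steps 5 and 6 form the convergent arene branch.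

**Steps most likely to fail**

Step 1 (labelled as a new method). What may go wrong:
- the dienamine may react as a 1-aminodiene in a [4+2] cyclocondensation with methacrolein;
- it may attack through its α-carbon instead of its γ-carbon;
- ring closure may outrun epimerisation at C3;
- the aldol may show poor facial selectivity.

Fallback: the ring is taken from commercial cis-2,6-dimethylcyclohexanone and the quaternary carbon is made by enolate alkylation instead of annulation. The fallback sets out from vinyl iodide 13. Iodine–lithium exchange (t-BuLi, Et2O, −78 °C) and opening of oxirane should give (3E)-3-methyl-5-(2,3,5,6-tetramethoxyphenyl)pent-3-en-1-ol F1, which I2/PPh3/imidazole should turn into 3-[(2E)-5-iodo-3-methylpent-2-en-1-yl]-1,2,4,5-tetramethoxybenzene F2. cis-2,6-Dimethylcyclohexanone is desymmetrised by enantioselective deprotonation with a chiral lithium bis(1-phenylethyl)amide of the appropriate configuration in the presence of Me3SiCl to give trimethyl{[(6R)-2,6-dimethylcyclohex-1-en-1-yl]oxy}silane F3. MeLi regenerates the lithium enolate, and its alkylation with F2 in THF/DMPU should give ketone 17 after separation from its C2 epimer. The route is rejoined at 17, before step 10.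

Step 12. What may go wrong: loss of regioselectivity between the two methoxy groups, or acid-induced migration of the exocyclic double bond.

Fallback: it sets out from quinone 19. Exhaustive hydrolysis of both vinylogous esters with NaOH in aqueous MeOH should give 3-{(2E)-5-[(1R,3R)-1,3-dimethyl-2-methylidenecyclohexyl]-3-methylpent-2-en-1-yl}-2,5-dihydroxycyclohexa-2,5-diene-1,4-dione F5. One equivalent of Me3SiCHN2 in MeOH/toluene should then methylate the less hindered hydroxyl, the one remote from the alkyl group. The route comes back at 20.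

Step 10. What may go wrong: the hindered carbonyl may fail to react, or the α-stereocentre may epimerise.

Fallback: a Peterson olefination, setting out from ketone 17. Addition of Me3SiCH2Li/CeCl3 (THF, −78 °C), which adds to hindered enolisable ketones without deprotonation, should give (2R,6R)-2,6-dimethyl-2-[(3E)-3-methyl-5-(2,3,5,6-tetramethoxyphenyl)pent-3-en-1-yl]-1-[(trimethylsilyl)methyl]cyclohexan-1-ol F4 (either carbinol epimer serves). Elimination with KH in THF leads to 18, where the route is rejoined.

Further compounds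
F1 | step 1 | (3E)-3-methyl-5-(2,3,5,6-tetramethoxyphenyl)pent-3-en-1-ol | COc1cc(OC)c(OC)c(C/C=C(\C)CCO)c1OC
F2 | step 1 | 3-[(2E)-5-iodo-3-methylpent-2-en-1-yl]-1,2,4,5-tetramethoxybenzene | COc1cc(OC)c(OC)c(C/C=C(\C)CCI)c1OC
F3 | step 1 | trimethyl{[(6R)-2,6-dimethylcyclohex-1-en-1-yl]oxy}silane | C[C@@H]1CCCC(C)=C1O[Si](C)(C)C
F5 | step 12 | 3-{(2E)-5-[(1R,3R)-1,3-dimethyl-2-methylidenecyclohexyl]-3-methylpent-2-en-1-yl}-2,5-dihydroxycyclohexa-2,5-diene-1,4-dione | OC1=CC(=O)C(O)=C(C/C=C(\C)CC[C@@]2(C)CCC[C@@H](C)C2=C)C1=O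
F4 | step 10 | (2R,6R)-2,6-dimethyl-2-[(3E)-3-methyl-5-(2,3,5,6-tetramethoxyphenyl)pent-3-en-1-yl]-1-[(trimethylsilyl)methyl]cyclohexan-1-ol | COc1cc(OC)c(OC)c(C/C=C(\C)CC[C@@]2(C)CCC[C@@H](C)C2(O)C[Si](C)(C)C)c1OC
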